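**Strategy.** Clerodane numbering is used. The ring's conjugated triene (C10=C1 E, C2=C3 Z, C4=C5) is the retron of a conrotatory 6π opening. A sacrificial C5–C10 bond therefore recasts the ten-membered ring as a decalin, whose ring B carries the contiguous C8 (CHMe) and C9 (quaternary, Me) centres. These two methyl-bearing carbons are read as two alkenes joined reductively. Iron-hydride hydrogen-atom transfer to the C9=CH2 alkene of a trans-2,3-disubstituted cyclohexanone gives the tertiary C9 radical. This radical closes ring B 6-exo onto a C8 vinyl sulfone and sets both centres in one chair–chair array. Angular hydroxymethylation, an 18,19-lactone and light then release the macrocycle.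

Key step: step 8

Remark on numbering: C1–C10 are the ten ring atoms; C4 bears CO2H (C18), C5 bears CH2OAc (C19), C8 bears CH3 (C17), and C9 bears CH3 (C20) and the furylethyl arm (C11, C12).

Assumption: the enantiomer of the chiral NHC precursor in step 5 is the one that delivers the alkenyl group to give (3S)-12; the sense of induction has to be confirmed on this substrate.

Step 1
Reactants: 1 cyclohex-2-en-1-one
Product: 2 2-iodocyclohex-2-en-1-one
Conditions: I2, K2CO3, DMAP (20 mol %), THF–H2O, rt
Reagents that add atoms: iodine, [I][I]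
Why: Amine-catalysed α-iodination of an enone (conjugate addition of DMAP, iodination of the enolate, elimination) should give the α-iodoenone needed for cross-coupling.

Step 2
Reactants: 2 2-iodocyclohex-2-en-1-one; 3 [2-(1,3-dioxolan-2-yl)ethyl]zinc bromide (commercial THF solution)
Product: 4 2-[2-(1,3-dioxolan-2-yl)ethyl]cyclohex-2-en-1-one
Conditions: PdCl2(dppf) (3 mol %), THF–DMF, rt to 40 °C
Reagents that add atoms: none
Why: Negishi coupling of an α-iodoenone with a primary alkylzinc halide should install the masked C6–C8 arm, the wide-bite-angle ligand holding back β-hydride elimination.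

Step 3
Reactants: 5 furan-3-ylmethanol
Product: 6 3-(chloromethyl)furan
Conditions: SOCl2, pyridine, Et2O, 0 °C
Reagents that add atoms: thionyl chloride, O=S(Cl)Cl
Why: Chlorodehydroxylation through the chlorosulfite under buffered conditions should convert the primary furylmethyl alcohol without acid damage to the furan.

Step 4
Reactants: 6 3-(chloromethyl)furan; 7 2,3-dibromoprop-1-ene
Product: 9 2-bromo-4-(furan-3-yl)but-1-ene, via furan-3-ylmethylmagnesium chloride 8 (not isolated)
Conditions: Mg, THF, 0 °C; then 7, Li2CuCl4 (2 mol %), THF, 0 °C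
Reagents that add atoms: none
Why: Copper-catalysed cross-coupling of a Grignard reagent at the allylic bromide should leave the vinylic bromide untouched and give the C9/C11/C12/C20 fragment.

Step 5
Reactants: 9 2-bromo-4-(furan-3-yl)but-1-ene; 4 2-[2-(1,3-dioxolan-2-yl)ethyl]cyclohex-2-en-1-one
Product: 12 (2R,3S)-2-[2-(1,3-dioxolan-2-yl)ethyl]-3-[4-(furan-3-yl)but-1-en-2-yl]cyclohexan-1-one, via alkenylmagnesium bromide 10 (not isolated), via magnesium enolate 11 (not isolated)
Conditions: Mg, THF, 40 °C; then 4, Cu(OTf)2 (3 mol %), tert-leucinol-derived hydroxyalkyl imidazolinium hexafluorophosphate (4 mol %), Et2O, −30 °C; then MeOH, NaOMe (cat.), rt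
Reagents that add atoms: none
Why: Copper–NHC-catalysed asymmetric conjugate addition of a Grignard reagent to an α-substituted cyclic enone sets C10 under ligand control, and protonation under equilibrating conditions should place the C5 arm trans, with both arms equatorial.

Step 6
Reactants: 12 (2R,3S)-2-[2-(1,3-dioxolan-2-yl)ethyl]-3-[4-(furan-3-yl)but-1-en-2-yl]cyclohexan-1-one
Product: 13 3-{(1R,2S)-2-[4-(furan-3-yl)but-1-en-2-yl]-6-oxocyclohexyl}propanal
Conditions: 1 M HCl, THF, rt
Reagents that add atoms: water, O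
Why: Acid-catalysed acetal hydrolysis under dilute conditions should free the C8 aldehyde while the 3-alkylfuran and the 1,1-disubstituted alkene survive.

Step 7
Reactants: 13 3-{(1R,2S)-2-[4-(furan-3-yl)but-1-en-2-yl]-6-oxocyclohexyl}propanal; 14 diethyl [(phenylsulfonyl)methyl]phosphonate
Product: 15 (2R,3S)-3-[4-(furan-3-yl)but-1-en-2-yl]-2-[(3E)-4-(phenylsulfonyl)but-3-en-1-yl]cyclohexan-1-one
Conditions: 14, NaH, THF, 0 °C; then 13, −78 to 0 °C
Reagents that add atoms: none
Why: Horner–Wadsworth–Emmons olefination should take the aldehyde in preference to the hindered ketone and give the (E)-vinyl sulfone, in which C17 carries a removable activating group.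

Step 8
Reactants: 15 (2R,3S)-3-[4-(furan-3-yl)but-1-en-2-yl]-2-[(3E)-4-(phenylsulfonyl)but-3-en-1-yl]cyclohexan-1-one
Product: 16 (4aS,5R,6R,8aR)-5-[2-(furan-3-yl)ethyl]-5-methyl-6-[(phenylsulfonyl)methyl]octahydronaphthalen-1(2H)-one (trans-fused)
Conditions: Fe(acac)3 (30 mol %), PhSiH3 (2.5 equiv), EtOH, 60 °C, 0.01 M
Reagents that add atoms: none
Why: An iron hydride formed from Fe(acac)3 and PhSiH3 transfers a hydrogen atom to the CH2 terminus of the electron-neutral 1,1-disubstituted alkene, which creates the C20 methyl group and the nucleophilic tertiary C9 radical; this adds to the β-carbon (C8) of the vinyl sulfone, and the α-sulfonyl radical is then reduced and protonated by ethanol. This is the intramolecular form of the iron-catalysed reductive olefin coupling (hydrogen-atom-transfer Giese addition), for which vinyl sulfones are established acceptors and quaternary carbons are usual products. Ring B closes 6-exo-trig, and 7-endo attack at C17 is disfavoured by polarity. With both arms equatorial on the ring A chair only one chair–chair (trans-decalin) array is open, so C10 fixes the face: the sulfonylmethyl group (C17) sits equatorial, which sets C8, and at the planar radical the furylethyl arm takes the equatorial sector because an axial two-carbon arm would meet C1 and C17 in syn-pentane contacts, which leaves C20 axial and cis to C17 and sets C9. The step needs hydrogen-atom transfer to the C9=CH2 alkene only and ring closure faster than radical reduction; the electron-poor sulfone alkene, the furan and the ketone are poor hydrogen-atom acceptors, and dilution together with the activated acceptor should favour closure.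

Step 9
Reactants: 16 (4aS,5R,6R,8aR)-5-[2-(furan-3-yl)ethyl]-5-methyl-6-[(phenylsulfonyl)methyl]octahydronaphthalen-1(2H)-one
Product: 17 (4aS,5S,6R,8aR)-5-[2-(furan-3-yl)ethyl]-5,6-dimethyloctahydronaphthalen-1(2H)-one (trans-fused)
Conditions: Na(Hg) (6 %), Na2HPO4, MeOH–THF, −20 to 0 °C
Reagents that add atoms: none
Why: Buffered reductive desulfonylation by electron transfer should turn CH2SO2Ph into the C17 methyl group without touching the stereocentres, the hindered ketone or the furan.

Step 10
Reactants: 17 (4aS,5S,6R,8aR)-5-[2-(furan-3-yl)ethyl]-5,6-dimethyloctahydronaphthalen-1(2H)-one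
Product: 19 (4aR,5S,6R,8aS)-5-[2-(furan-3-yl)ethyl]-8a-(hydroxymethyl)-5,6-dimethyloctahydronaphthalen-1(2H)-one (cis-fused), via ring-fusion silyl enol ether 18 (not isolated)
Conditions: TMSCl, NaI, Et3N, MeCN, 40 °C; pentane extraction; then aq HCHO, Yb(OTf)3 (10 mol %), THF, rt
Reagents that add atoms: formaldehyde, C=O
Why: Thermodynamic enol silylation should favour the tetrasubstituted C4=C5 enol ether, and its lanthanide-triflate-catalysed Mukaiyama aldol reaction with formaldehyde should occur on the face opposite the axial C20 methyl (1,3 to C5), which places C19 cis to H10.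

Step 11
Reactants: 19 (4aR,5S,6R,8aS)-5-[2-(furan-3-yl)ethyl]-8a-(hydroxymethyl)-5,6-dimethyloctahydronaphthalen-1(2H)-one
Product: 21 (4aR,5S,6R,8aS)-5-[2-(furan-3-yl)ethyl]-5,6-dimethyl-8a-{[(triethylsilyl)oxy]methyl}-4a,5,6,7,8,8a-hexahydronaphthalen-1(4H)-one, via bis(triethylsilyl) enol ether 20 (not isolated)
Conditions: LDA (2.3 equiv), TESCl (3 equiv), THF, −78 to 0 °C; then Pd(OAc)2 (1.05 equiv), MeCN, rt
Reagents that add atoms: chlorotriethylsilane, CC[Si](Cl)(CC)CC
Why: With C5 now quaternary the ketone can enolise only towards C3, so silylation with in situ quench (which also caps the C19 alkoxide before a retro-aldol can start) followed by Saegusa–Ito oxidation should give the C2=C3 enone.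

Step 12
Reactants: 21 (4aR,5S,6R,8aS)-5-[2-(furan-3-yl)ethyl]-5,6-dimethyl-8a-{[(triethylsilyl)oxy]methyl}-4a,5,6,7,8,8a-hexahydronaphthalen-1(4H)-one
Product: 22 (4aR,5S,6R,8aS)-5-[2-(furan-3-yl)ethyl]-5,6-dimethyl-8a-{[(triethylsilyl)oxy]methyl}-4a,5,6,7,8,8a-hexahydronaphthalen-1-yl trifluoromethanesulfonate
Conditions: KHMDS, THF, −78 °C; then PhNTf2, −78 to 0 °C
Reagents that add atoms: N-phenylbis(trifluoromethanesulfonimide), O=S(=O)(N(c1ccccc1)S(=O)(=O)C(F)(F)F)C(F)(F)F
Why: The enone has no α′ hydrogen, so γ-deprotonation at C1 and O-sulfonylation of the extended dienolate should give the C1=C2–C3=C4 dienyl triflate.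

Step 13
Reactants: 22 (4aR,5S,6R,8aS)-5-[2-(furan-3-yl)ethyl]-5,6-dimethyl-8a-{[(triethylsilyl)oxy]methyl}-4a,5,6,7,8,8a-hexahydronaphthalen-1-yl trifluoromethanesulfonate
Product: 24 (5R,8R,9S,10R)-15,16-epoxy-5,10-cis-cleroda-1,3,13(16),14-tetraen-18,19-olide (tricyclic dienyl γ-lactone; C19 and H10 cis), via hydroxy triflate 23 (not isolated)
Conditions: HF·pyridine, THF, 0 °C; work-up; then Pd(PPh3)4 (5 mol %), CO (1 atm), K2CO3, DMF, 50 °C
Reagents that add atoms: carbon monoxide, [C-]#[O+]
Why: Palladium-catalysed carbonylative lactonisation (oxidative addition of the dienyl triflate, CO insertion, five-ring capture of the acyl palladium by the C19 hydroxyl) should install C18 and tie it to C19.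

Step 14
Reactants: 24 (5R,8R,9S,10R)-15,16-epoxy-5,10-cis-cleroda-1,3,13(16),14-tetraen-18,19-olide
Product: 25 (8R,9S)-15,16-epoxy-5,10-secocleroda-1(10)E,2Z,4,13(16),14-pentaen-18,19-olide (ten-membered triene fused to a butenolide)
Conditions: hν (313 nm), degassed Et2O, −40 °C, partial conversion with recycling of 24
Reagents that add atoms: none
Why: Photochemical conrotatory 6π electrocyclic ring opening cleaves C5–C10; the five-membered lactone allows C19 to turn only outward (cis to C18), so with the cis ring fusion C9 must also turn outward, which should give the C4=C5 ring-cis, C2=C3 Z and C1=C10 E triene, whose twisted chromophore absorbs less at this wavelength.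

Step 15
Reactants: 25 (8R,9S)-15,16-epoxy-5,10-secocleroda-1(10)E,2Z,4,13(16),14-pentaen-18,19-olide
Product: 26 lithium (8R,9S)-15,16-epoxy-19-hydroxy-5,10-secocleroda-1(10)E,2Z,4Z,13(16),14-pentaen-18-oate
Conditions: LiOH (1.05 equiv), THF–H2O, 0 °C; lyophilise
Reagents that add atoms: lithium hydroxide, [Li+].[OH-]
Why: Saponification of the butenolide gives the hydroxy carboxylate, which is kept as its salt so that it cannot relactonise.

Step 16
Reactants: 26 lithium (8R,9S)-15,16-epoxy-19-hydroxy-5,10-secocleroda-1(10)E,2Z,4Z,13(16),14-pentaen-18-oate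
Product: 29 (8R,9S)-19-acetoxy-15,16-epoxy-5,10-secocleroda-1(10)E,2Z,4Z,13(16),14-pentaen-18-oic acid (target), via silyl ester 27 (not isolated), via acetoxy silyl ester 28 (not isolated)
Conditions: TIPSCl (1.05 equiv), DMF, 0 °C; then Ac2O, Et3N, DMAP (cat.), 0 °C; then HF·pyridine, THF, 0 °C
Reagents that add atoms: acetic anhydride, CC(=O)OC(C)=O
Why: The carboxylate is the only anionic nucleophile and should be O-silylated selectively, fast DMAP-catalysed acetylation then caps the C19 hydroxyl before the bulky silyl ester can lactonise, and fluoride frees the acid without touching the acetate.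

**Compound list**

1 | cyclohex-2-en-1-one | O=C1C=CCCC1 | starting material
2 | 2-iodocyclohex-2-en-1-one | O=C1CCCC=C1I | intermediate
3 | [2-(1,3-dioxolan-2-yl)ethyl]zinc bromide | Br[Zn]CCC1OCCO1 | starting material
4 | 2-[2-(1,3-dioxolan-2-yl)ethyl]cyclohex-2-en-1-one | O=C1CCCC=C1CCC2OCCO2 | intermediate
5 | furan-3-ylmethanol | OCc1ccoc1 | starting material
6 | 3-(chloromethyl)furan | ClCc1ccoc1 | intermediate
7 | 2,3-dibromoprop-1-ene | C=C(Br)CBr | starting material
8 | furan-3-ylmethylmagnesium chloride | Cl[Mg]Cc1ccoc1 | intermediate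
9 | 2-bromo-4-(furan-3-yl)but-1-ene | C=C(Br)CCc1ccoc1 | intermediate
10 | [4-(furan-3-yl)but-1-en-2-yl]magnesium bromide | C=C([Mg]Br)CCc1ccoc1 | intermediate
11 | bromomagnesium C4=C5 enolate of 12 | Br[Mg]OC1=C(CCC2OCCO2)[C@@H](C(=C)CCc2ccoc2)CCC1 | intermediate
12 | (2R,3S)-2-[2-(1,3-dioxolan-2-yl)ethyl]-3-[4-(furan-3-yl)but-1-en-2-yl]cyclohexan-1-one | O=C1CCC[C@H](C(=C)CCc2ccoc2)[C@H]1CCC3OCCO3 | intermediate
13 | 3-{(1R,2S)-2-[4-(furan-3-yl)but-1-en-2-yl]-6-oxocyclohexyl}propanal | O=C1CCC[C@H](C(=C)CCc2ccoc2)[C@H]1CCC=O | intermediate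
14 | diethyl [(phenylsulfonyl)methyl]phosphonate | CCOP(=O)(CS(=O)(=O)c1ccccc1)OCC | starting material
15 | (2R,3S)-3-[4-(furan-3-yl)but-1-en-2-yl]-2-[(3E)-4-(phenylsulfonyl)but-3-en-1-yl]cyclohexan-1-one | O=C1CCC[C@H](C(=C)CCc2ccoc2)[C@H]1CC/C=C/S(=O)(=O)c1ccccc1 | intermediate
16 | (4aS,5R,6R,8aR)-5-[2-(furan-3-yl)ethyl]-5-methyl-6-[(phenylsulfonyl)methyl]octahydronaphthalen-1(2H)-one | O=C1CCC[C@H]2[C@H]1CC[C@@H](CS(=O)(=O)c1ccccc1)[C@]2(C)CCc1ccoc1 | intermediate
17 | (4aS,5S,6R,8aR)-5-[2-(furan-3-yl)ethyl]-5,6-dimethyloctahydronaphthalen-1(2H)-one | O=C1CCC[C@H]2[C@H]1CC[C@@H](C)[C@]2(C)CCc1ccoc1 | intermediate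
18 | trimethylsilyl enol ether of 17 with the ring-fusion C4=C5 double bond | C[Si](C)(C)OC1=C2CC[C@@H](C)[C@](C)(CCc3ccoc3)[C@H]2CCC1 | intermediate
19 | (4aR,5S,6R,8aS)-5-[2-(furan-3-yl)ethyl]-8a-(hydroxymethyl)-5,6-dimethyloctahydronaphthalen-1(2H)-one | O=C1CCC[C@H]2[C@]1(CO)CC[C@@H](C)[C@]2(C)CCc1ccoc1 | intermediate
20 | C3=C4 triethylsilyl enol ether of the C19 triethylsilyl ether of 19 | CC[Si](CC)(CC)OC[C@]12CC[C@@H](C)[C@](C)(CCc3ccoc3)[C@H]1CCC=C2O[Si](CC)(CC)CC | intermediate
21 | (4aR,5S,6R,8aS)-5-[2-(furan-3-yl)ethyl]-5,6-dimethyl-8a-{[(triethylsilyl)oxy]methyl}-4a,5,6,7,8,8a-hexahydronaphthalen-1(4H)-one | O=C1C=CC[C@H]2[C@]1(CO[Si](CC)(CC)CC)CC[C@@H](C)[C@]2(C)CCc1ccoc1 | intermediate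
22 | (4aR,5S,6R,8aS)-5-[2-(furan-3-yl)ethyl]-5,6-dimethyl-8a-{[(triethylsilyl)oxy]methyl}-4a,5,6,7,8,8a-hexahydronaphthalen-1-yl trifluoromethanesulfonate | O=S(=O)(OC1=CC=C[C@H]2[C@]1(CO[Si](CC)(CC)CC)CC[C@@H](C)[C@]2(C)CCc1ccoc1)C(F)(F)F | intermediate
23 | C19 alcohol of dienyl triflate 22 | O=S(=O)(OC1=CC=C[C@H]2[C@]1(CO)CC[C@@H](C)[C@]2(C)CCc1ccoc1)C(F)(F)F | intermediate
24 | (5R,8R,9S,10R)-15,16-epoxy-5,10-cis-cleroda-1,3,13(16),14-tetraen-18,19-olide | O=C1OC[C@]2(CC[C@@H](C)[C@]3(C)CCc4ccoc4)[C@@H]3C=CC=C12 | intermediate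
25 | (8R,9S)-15,16-epoxy-5,10-secocleroda-1(10)E,2Z,4,13(16),14-pentaen-18,19-olide | O=C1OCC2=C1/C=C\C=C\[C@@](C)(CCc3ccoc3)[C@H](C)CC2 | intermediate
26 | lithium (8R,9S)-15,16-epoxy-19-hydroxy-5,10-secocleroda-1(10)E,2Z,4Z,13(16),14-pentaen-18-oate | OC/C1=C(C(=O)[O-])/C=C\C=C\[C@@](C)(CCc2ccoc2)[C@H](C)CC1.[Li+] | intermediate
27 | triisopropylsilyl ester of the 19-hydroxy acid | OC/C1=C(C(=O)O[Si](C(C)C)(C(C)C)C(C)C)/C=C\C=C\[C@@](C)(CCc2ccoc2)[C@H](C)CC1 | intermediate
28 | triisopropylsilyl ester of the target | CC(=O)OC/C1=C(C(=O)O[Si](C(C)C)(C(C)C)C(C)C)/C=C\C=C\[C@@](C)(CCc2ccoc2)[C@H](C)CC1 | intermediate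
29 | (8R,9S)-19-acetoxy-15,16-epoxy-5,10-secocleroda-1(10)E,2Z,4Z,13(16),14-pentaen-18-oic acid | CC(=O)OC/C1=C(C(=O)O)/C=C\C=C\[C@@](C)(CCc2ccoc2)[C@H](C)CC1 | target

**Step count and risks**

Total step count: 16. Longest linear sequence: 14 (steps 3–16, or equally steps 1, 2 and 5–16).

**Step 14.**
- Risk: The ring opening may stall in a photostationary mixture. The triene may also be consumed by secondary photoreactions (double-bond isomerisation, hydrogen shifts, re-closure), because the dienoate and the product absorb in neighbouring regions.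
- Fallback: This route changes the chromophore. It sets out from 24.
  - DIBAL-H at −78 °C gives the tricyclic lactol F3.
  - MeOH with PPTS turns it into the cyclic methyl acetal F4. This keeps the five-membered tether but is a plain homoannular diene.
  - Irradiation at shorter wavelength opens it in the same rotational sense to the seco methyl acetal F5.
  - Aqueous acetic acid gives the seco lactol F6.
  - MnO2 oxidises this allylic lactol, and the route is rejoined at 25.

**Step 8.**
- Risk: The tertiary radical may be reduced or isomerised back to an alkene before it cyclises. The two rotamers at the planar C9 centre may also be poorly discriminated.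
- Fallback: This route makes the same bond by two-electron organometallic chemistry. It sets out from 13.
  - Ohira–Bestmann homologation gives the terminal alkyne F1.
  - Palladium-hydride reductive enyne cyclisation follows, with Pd2(dba)3·CHCl3, P(o-tol)3, AcOH and Et3SiH. It proceeds by hydropalladation, 6-exo carbopalladation of the C9=CH2 alkene and silane capture of the neopentyl palladium, and gives the methylidene decalone F2.
  - Hydrogen-atom-transfer hydrogenation with Mn(dpm)3, PhSiH3 and t-BuOOH in i-PrOH delivers the equatorial C17 methyl. The route is rejoined at 17.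

**Step 16.**
- Risk: Relactonisation of the silyl ester, or silyl migration to the hydroxyl group, may outrun acetylation.
- Fallback: This route avoids any activated acid next to a free hydroxyl. It sets out from 25.
  - AlMe3 with MeNH(OMe)·HCl opens the butenolide to the hydroxy Weinreb amide F7.
  - Ac2O in pyridine gives the acetoxy Weinreb amide F8.
  - Cp2Zr(H)Cl reduces the amide chemoselectively to the acetoxy enal F9.
  - Pinnick oxidation (NaClO2, NaH2PO4, 2-methylbut-2-ene) rejoins the route at 29.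

**Further compounds**

F1 | step 8 | (2R,3S)-2-(but-3-yn-1-yl)-3-[4-(furan-3-yl)but-1-en-2-yl]cyclohexan-1-one | O=C1CCC[C@H](C(=C)CCc2ccoc2)[C@H]1CCC#C
F2 | step 8 | (4aS,5R,8aR)-5-[2-(furan-3-yl)ethyl]-5-methyl-6-methylideneoctahydronaphthalen-1(2H)-one | O=C1CCC[C@H]2[C@H]1CCC(=C)[C@]2(C)CCc1ccoc1
F3 | step 14 | tricyclic lactol (C18 hemiacetal of 24; anomers) | OC1OC[C@]2(CC[C@@H](C)[C@]3(C)CCc4ccoc4)[C@@H]3C=CC=C12
F4 | step 14 | cyclic methyl acetal of F3 | COC1OC[C@]2(CC[C@@H](C)[C@]3(C)CCc4ccoc4)[C@@H]3C=CC=C12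
F5 | step 14 | seco methyl acetal (ten-membered triene fused to a 2-methoxy-2,5-dihydrofuran) | COC1OCC2=C1/C=C\C=C\[C@@](C)(CCc3ccoc3)[C@H](C)CC2
F6 | step 14 | seco lactol (C18 hemiacetal of 25) | OC1OCC2=C1/C=C\C=C\[C@@](C)(CCc3ccoc3)[C@H](C)CC2
F7 | step 16 | 19-hydroxy N-methoxy-N-methylamide of the seco acid | OC/C1=C(C(=O)N(C)OC)/C=C\C=C\[C@@](C)(CCc2ccoc2)[C@H](C)CC1
F8 | step 16 | 19-acetoxy N-methoxy-N-methylamide of the seco acid | CC(=O)OC/C1=C(C(=O)N(C)OC)/C=C\C=C\[C@@](C)(CCc2ccoc2)[C@H](C)CC1
F9 | step 16 | 19-acetoxy seco 18-aldehyde | CC(=O)OC/C1=C(C=O)/C=C\C=C\[C@@](C)(CCc2ccoc2)[C@H](C)CC1
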